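The bicycle is cut at C8a–C3a and C8a–C8. Around the seven-membered ring, C3a, C4, C5, C6, C7 and C8 carry C3, O, H, CH3, O and H. This is the pattern of a 2,5-dioxygenated toluene, and quaternary C8a is the one extra carbon. An intramolecular Buchner reaction of an α-methyl diazoketone therefore closes the cyclopentanone, expands the arene to the cycloheptatriene and sets C8a in one operation. The precursor is a 2-diazo-5-aryl-6-methylhept-5-en-3-one. C3 stays sp2 (isopropylidene), and the two aryl oxygens differ (C4–OTIPS, C7–OMe) so that the C4 and C7 carbonyls can be released one at a time.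

Key step: step 10

Convention: azulene numbering is used throughout; α is the face that carries the C8a methyl group and β the opposite face (in the target the oxygens at C1, C3 and C4 and the C3a hydrogen are all β).
Remark on step 10: the ligand is used as the enantiomer that favours the (8aS) product, and step 11 removes the minor enantiomer as a separable diastereomer.
Remark on the aryl oxygens: a methyl dienol ether at C4 would need acid, which protonates such ethers at the remote isopropylidene carbon and draws the double bond into C3=C3a; two equal enol ethers would also give an enedione whose C7 carbonyl is the more reactive one. A silyl ether on the C4 oxygen avoids both problems.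
Remark on C3: a carbinol centre at C3 in the precursor would end up with its larger isopropyl group trans to the C8a methyl group, the opposite of the target, so C3 is kept trigonal until step 17.

Step 1
Reactants: 1 4-methoxy-3-methylphenol
Product: 2 2-bromo-4-methoxy-5-methylphenol
Conditions: NBS (1.0 equiv), MeCN, 0 °C
Reagents that add atoms: N-bromosuccinimide, O=C1CCC(=O)N1Br
Why: Electrophilic aromatic bromination is directed by the free hydroxyl group, whose para position is occupied and whose other ortho position is wedged between OH and CH3, so bromine should enter para to the methyl group.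

Step 2
Reactants: 2 2-bromo-4-methoxy-5-methylphenol
Product: 3 (2-bromo-4-methoxy-5-methylphenoxy)triisopropylsilane
Conditions: TIPSCl, imidazole, DMF, rt
Reagents that add atoms: chlorotriisopropylsilane, CC(C)[Si](Cl)(C(C)C)C(C)C
Why: Standard silyl ether formation; the triisopropylsilyl group is chosen because it withstands aqueous phosphate, lithium amide and the ester cleavage and later becomes the fluoride-labile dienol ether at C4.

Step 3
Reactants: 3 (2-bromo-4-methoxy-5-methylphenoxy)triisopropylsilane
Product: 4 triisopropyl[4-methoxy-5-methyl-2-(4,4,5,5-tetramethyl-1,3,2-dioxaborolan-2-yl)phenoxy]silane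
Conditions: B2pin2, Pd(dppf)Cl2 (5 mol %), KOAc, 1,4-dioxane, 90 °C
Reagents that add atoms: bis(pinacolato)diboron, CC1(C)OB(OC1(C)C)B1OC(C)(C)C(C)(C)O1
Why: Miyaura borylation converts the bromide without passing through an ortho-metalated aryl silyl ether, which would be prone to oxygen-to-carbon silyl migration.

Step 4
Reactants: 5 methyl 4-methyl-3-oxopentanoate
Product: 7 methyl (Z)-4-methyl-3-(trifluoromethylsulfonyloxy)pent-2-enoate, via sodium enolate 6 (not isolated)
Conditions: NaH, Et2O, 0 °C; then Tf2O, 0 °C
Reagents that add atoms: sodium hydride (sodium of 6 only), [Na+].[H-]; trifluoromethanesulfonic anhydride, O=S(=O)(OS(=O)(=O)C(F)(F)F)C(F)(F)F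
Why: O-Sulfonylation of the chelated sodium enolate of a β-keto ester places the triflate cis to the ester and should give the (Z)-enol triflate.

Step 5
Reactants: 4 aryl pinacol boronate; 7 (Z)-enol triflate
Product: 8 methyl (Z)-3-[5-methoxy-4-methyl-2-(triisopropylsilyloxy)phenyl]-4-methylpent-2-enoate
Conditions: Pd(OAc)2 (3 mol %), SPhos (6 mol %), K3PO4, THF/H2O, 40 °C
Reagents that add atoms: none
Why: Suzuki–Miyaura coupling of a β-triflyloxy acrylate proceeds with retention of the alkene geometry, and the bulky electron-rich biaryl phosphine copes with the ortho-substituted boronate.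

Step 6
Reactants: 8 (Z)-enoate
Product: 10 methyl 3-[5-methoxy-4-methyl-2-(triisopropylsilyloxy)phenyl]-4-methylpent-3-enoate, via lithium dienolate 9 (not isolated)
Conditions: LiN(iPr)2 (1.3 equiv), DMPU, THF, −78 to −40 °C; then inverse quench into AcOH/THF, −78 °C
Reagents that add atoms: lithium diisopropylamide (lithium of 9 only), [Li+].CC(C)[N-]C(C)C
Why: Deconjugative protonation: the amide base removes the only γ-hydrogen (the isopropyl methine) and dienolate 9 is protonated kinetically at the α-carbon, which shifts the double bond into the tetrasubstituted β,γ-position.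

Step 7
Reactants: 10 β,γ-unsaturated methyl ester
Product: 12 3-[5-methoxy-4-methyl-2-(triisopropylsilyloxy)phenyl]-4-methylpent-3-enoic acid, via trimethylstannyl ester 11 (not isolated)
Conditions: Me3SnOH (5 equiv), 1,2-dichloroethane, 70 °C; then 1 M HCl wash
Reagents that add atoms: trimethyltin hydroxide, C[Sn](C)(C)O
Why: Ester cleavage with Me3SnOH is close to neutral, so the aryl silyl ether should stay in place and the double bond should not be drawn back into conjugation, both of which are at risk with hydroxide.

Step 8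
Reactants: 13 N-ethyl-N-nitrosourea
Product: 14 diazoethane (dried ethereal solution)
Conditions: KOH (40 % aq), Et2O, −10 °C; ether layer decanted and dried over KOH pellets
Reagents that add atoms: none
Why: Base-induced fragmentation of an N-alkyl-N-nitrosourea is the standard way to an ethereal diazoalkane solution.

Step 9
Reactants: 12 β,γ-unsaturated acid; 14 diazoethane
Product: 16 2-diazo-5-[5-methoxy-4-methyl-2-(triisopropylsilyloxy)phenyl]-6-methylhept-5-en-3-one, via acid chloride 15 (not isolated)
Conditions: 1-chloro-N,N,2-trimethylprop-1-en-1-amine, CH2Cl2, 0 °C; then added to 14 (4 equiv), Et2O, −20 to 0 °C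
Reagents that add atoms: 1-chloro-N,N,2-trimethylprop-1-en-1-amine (chlorine of 15 only), CC(C)=C(Cl)N(C)C
Why: The α-chloroenamine makes the acid chloride without releasing hydrogen chloride, which spares the acid-sensitive styrene, and acylation of diazoethane (first stage of an Arndt–Eistert sequence) gives the α-methyl diazoketone while a second equivalent of 14 takes up the hydrogen chloride.

Step 10
Reactants: 16 α-methyl diazoketone
Product: 18 (8aS)-7-methoxy-6,8a-dimethyl-3-(propan-2-ylidene)-4-(triisopropylsilyloxy)-2,3-dihydroazulen-1(8aH)-one, via norcaradiene 17 (not isolated)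
Conditions: [Cu(MeCN)4]PF6 (5 mol %), 2,2′-(propane-2,2-diyl)bis(4-tert-butyl-4,5-dihydrooxazole) (6 mol %; ligand enantiomer chosen for (8aS)-18), NaB[3,5-(CF3)2C6H3]4 (6 mol %), CH2Cl2, 40 °C, slow addition of 16; Et3N-deactivated silica
Reagents that add atoms: none
Why: The cationic copper bis(oxazoline) complex expels N2 from 16 and the electrophilic acyl(methyl)carbenoid cyclopropanates the arene across the ipso carbon (C3a) and the free ortho carbon (C8); norcaradiene 17 then opens by a disrotatory 6π electrocyclic reaction to cycloheptatriene 18. The closest known reaction is the intramolecular Buchner reaction of 2-diazo-5-arylpentan-3-ones to 8a-methylazulenones, which is also known in enantioselective form with copper bis(oxazoline) catalysts. The five-membered ring is closed by the C8a–C3a bond of the [2+1] cycloaddition, reached through the three-atom tether C1–C2–C3, and the seven-membered ring results from the C8a–C8 bond followed by cleavage of C3a–C8, a six-to-seven ring expansion. C8a is the only new stereocentre and is set by the arene face that the ligand-bound carbenoid attacks; since each twisted conformer about the aryl–C3 bond offers only one face, selection may be incomplete, and step 11 therefore removes the wrong enantiomer as a diastereomer. Regioselectivity is secured by the silyloxy group, which blocks the second ortho carbon, and chemoselectivity over C3=CMe2 by geometry: the arene stands nearly perpendicular to the alkene plane and turns its π face to the tether, whereas the alkene could be reached only through a strained, fully substituted bicyclo[2.1.0]pentanone. The fully substituted C8a cannot tautomerise, but 18 must be kept from acid, which would trigger the aromatising rearrangement to a 2-tetralone.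

Step 11
Reactants: 18 azulenone
Product: 19 (1R,8aS)-7-methoxy-6,8a-dimethyl-3-(propan-2-ylidene)-4-(triisopropylsilyloxy)-1,2,3,8a-tetrahydroazulen-1-ol (1β-OH)
Conditions: (S)-Me-CBS oxazaborolidine (20 mol %), BH3·SMe2, toluene, −30 °C; MeOH quench; chromatography
Reagents that add atoms: none
Why: Corey–Bakshi–Shibata reduction: with quaternary C8a as the large and C2H2 as the small flank the (S)-catalyst should deliver hydride to the α face and give the (1R) alcohol with the hydroxyl group on the β face under reagent control, at a stage where C3a is still trigonal so that the methyl and vinyl groups on C8a shield the two faces about equally, and any (8aR) material becomes a diastereomer that is removed by chromatography.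

Step 12
Reactants: 19 1β-alcohol
Product: 20 (1R,8aS)-7-methoxy-6,8a-dimethyl-3-(propan-2-ylidene)-4-(triisopropylsilyloxy)-1,2,3,8a-tetrahydroazulen-1-yl acetate
Conditions: Ac2O, Et3N, DMAP (cat.), CH2Cl2, rt
Reagents that add atoms: acetic anhydride, CC(=O)OC(C)=O
Why: DMAP-catalysed acylation esterifies the neopentyl-type secondary alcohol with retention at C1 and under basic conditions that the two enol ethers tolerate.

Step 13
Reactants: 20 silyl dienol ether acetate
Product: 22 (1R,3aR,8aS)-7-methoxy-6,8a-dimethyl-4-oxo-3-(propan-2-ylidene)-1,2,3,3a,4,8a-hexahydroazulen-1-yl acetate (trans-fused; 3a-H β), via tetrabutylammonium dienolate 21 (not isolated)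
Conditions: TBAF (1.1 equiv), AcOH (2 equiv), THF, −20 °C
Reagents that add atoms: tetrabutylammonium fluoride (cation of 21 only), CCCC[N+](CCCC)(CCCC)CCCC.[F-]
Why: Fluoride cleavage of the silyl dienol ether releases dienolate 21, which, unlike a dienol ether under acid, is protonated kinetically at the α-carbon C3a (deconjugative protonation) and from the β face, anti to the adjacent C8a methyl group, so the trans-fused ketone with the isopropylidene group intact should result, while the acetic acid buffer and the low temperature suppress re-enolisation.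

Step 14
Reactants: 22 trans-fused C4 ketone
Product: 24 (1R,3aR,4S,8aS)-4-hydroxy-6,8a-dimethyl-7-oxo-3-(propan-2-ylidene)-1,2,3,3a,4,7,8,8a-octahydroazulen-1-yl acetate (4α-OH), via 4α-alcohol 23 (not isolated)
Conditions: NaBH4, CeCl3·7H2O, MeOH/THF, −78 °C; then 1 M HCl, THF, 0 °C
Reagents that add atoms: water, O
Why: Luche 1,2-reduction followed by enol ether hydrolysis: hydride should approach C4 from the β face because the axial C8a methyl group, in a 1,3 relationship, guards the α face (as with ring ketones 1,3 to an angular methyl group in trans-fused systems), which gives the axial 4α-alcohol 23, and dilute acid then protonates the cross-conjugated enol ether at C8 and releases the C7 enone without touching C5=C6.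

Step 15
Reactants: 25 4-hydroxybenzoic acid
Product: 27 4-(tert-butyldimethylsilyloxy)benzoic acid, via bis-silyl derivative 26 (not isolated)
Conditions: TBSCl (2.3 equiv), imidazole, DMF, rt; then AcOH/THF/H2O 3:1:1, rt
Reagents that add atoms: tert-butylchlorodimethylsilane, CC(C)(C)[Si](C)(C)Cl
Why: Exhaustive silylation followed by selective hydrolysis of the much more labile silyl ester leaves the aryl silyl ether in place.

Step 16
Reactants: 24 4α-hydroxy enone; 27 4-(tert-butyldimethylsilyloxy)benzoic acid
Product: 28 (1R,3aR,4R,8aS)-1-acetoxy-6,8a-dimethyl-7-oxo-3-(propan-2-ylidene)-1,2,3,3a,4,7,8,8a-octahydroazulen-4-yl 4-(tert-butyldimethylsilyloxy)benzoate (4β-ester)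
Conditions: PPh3, DIAD, toluene, 0 °C to rt
Reagents that add atoms: none
Why: Mitsunobu esterification: the carboxylate displaces the oxyphosphonium group from the open β face with inversion, so the 4α-alcohol becomes the equatorial 4β-ester in the step that acylation would need anyway, and the electron-poor γ-position of the enone disfavours ionisation and allylic transposition.

Step 17
Reactants: 28 4β-ester
Product: 29 β-epoxide of 28 at C3=CMe2 (spiro oxirane; oxygen on the β face of C3)
Conditions: mCPBA, NaHCO3, CH2Cl2, 0 °C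
Reagents that add atoms: 3-chloroperbenzoic acid, OOC(=O)c1cccc(Cl)c1
Why: Prilezhaev epoxidation attacks the only electron-rich alkene, and since C3a shows only its hydrogen on the β face while C4 with its ester and the C8a methyl group cover the α face, oxygen should be delivered from the β face, which sets C3.

Step 18
Reactants: 29 β-epoxide
Product: 31 (1R,3S,3aR,4R,8aS)-1-acetoxy-3-hydroxy-6,8a-dimethyl-7-oxo-3-(prop-1-en-2-yl)-1,2,3,3a,4,7,8,8a-octahydroazulen-4-yl 4-hydroxybenzoate, via trimethylsilyl ether 30 (not isolated)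
Conditions: TMSOTf (1.5 equiv), 2,6-lutidine (3 equiv), CH2Cl2, −78 °C; then HF·pyridine, pyridine, THF, 0 °C
Reagents that add atoms: trimethylsilyl trifluoromethanesulfonate (silyl group of 30 only), C[Si](C)(C)OS(=O)(=O)C(F)(F)F
Why: Silyl triflate promoted isomerisation of a fully substituted epoxide to an allylic silyl ether: the exocyclic C–O bond should ionise because positive charge at ring carbon C3 is disfavoured by the acyloxy-bearing carbons C1 and C4 two bonds away, a methyl proton is lost to the base and the C3–O bond is never broken, so C3 keeps its configuration, and fluoride then removes both silyl groups.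

Step 19
Reactants: 31 isopropenyl carbinol
Product: 32 (1R,3R,3aR,4R,8aS)-1-acetoxy-3-hydroxy-6,8a-dimethyl-7-oxo-3-(propan-2-yl)-1,2,3,3a,4,7,8,8a-octahydroazulen-4-yl 4-hydroxybenzoate (target)
Conditions: H2 (1 atm), RhCl(PPh3)3 (10 mol %), benzene/EtOH 1:1, rt
Reagents that add atoms: none
Why: Homogeneous hydrogenation with RhCl(PPh3)3 responds to steric access and should saturate the 1,1-disubstituted isopropenyl group while the trisubstituted conjugated C5=C6 bond, the esters and the ketone remain, the selectivity known from the reduction of carvone to carvotanacetone.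

Compound list
1 | 4-methoxy-3-methylphenol | COc1ccc(O)cc1C | starting material
2 | 2-bromo-4-methoxy-5-methylphenol | COc1cc(Br)c(O)cc1C | intermediate
3 | (2-bromo-4-methoxy-5-methylphenoxy)triisopropylsilane | COc1cc(Br)c(O[Si](C(C)C)(C(C)C)C(C)C)cc1C | intermediate
4 | triisopropyl[4-methoxy-5-methyl-2-(4,4,5,5-tetramethyl-1,3,2-dioxaborolan-2-yl)phenoxy]silane | COc1cc(B2OC(C)(C)C(C)(C)O2)c(O[Si](C(C)C)(C(C)C)C(C)C)cc1C | intermediate
5 | methyl 4-methyl-3-oxopentanoate | COC(=O)CC(=O)C(C)C | starting material
6 | sodium (Z)-enolate of 5 | [Na+].COC(=O)/C=C(\[O-])C(C)C | intermediate (not isolated)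
7 | methyl (Z)-4-methyl-3-(trifluoromethylsulfonyloxy)pent-2-enoate | COC(=O)/C=C(\OS(=O)(=O)C(F)(F)F)C(C)C | intermediate
8 | methyl (Z)-3-[5-methoxy-4-methyl-2-(triisopropylsilyloxy)phenyl]-4-methylpent-2-enoate | COC(=O)/C=C(\c1cc(OC)c(C)cc1O[Si](C(C)C)(C(C)C)C(C)C)C(C)C | intermediate
9 | lithium dienolate of 8 | [Li+].COC([O-])=CC(=C(C)C)c1cc(OC)c(C)cc1O[Si](C(C)C)(C(C)C)C(C)C | intermediate (not isolated)
10 | methyl 3-[5-methoxy-4-methyl-2-(triisopropylsilyloxy)phenyl]-4-methylpent-3-enoate | COC(=O)CC(=C(C)C)c1cc(OC)c(C)cc1O[Si](C(C)C)(C(C)C)C(C)C | intermediate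
11 | trimethylstannyl ester of 12 | C[Sn](C)(C)OC(=O)CC(=C(C)C)c1cc(OC)c(C)cc1O[Si](C(C)C)(C(C)C)C(C)C | intermediate (not isolated)
12 | 3-[5-methoxy-4-methyl-2-(triisopropylsilyloxy)phenyl]-4-methylpent-3-enoic acid | OC(=O)CC(=C(C)C)c1cc(OC)c(C)cc1O[Si](C(C)C)(C(C)C)C(C)C | intermediate
13 | N-ethyl-N-nitrosourea | CCN(N=O)C(N)=O | starting material
14 | diazoethane | CC=[N+]=[N-] | intermediate
15 | acid chloride of 12 | ClC(=O)CC(=C(C)C)c1cc(OC)c(C)cc1O[Si](C(C)C)(C(C)C)C(C)C | intermediate (not isolated)
16 | 2-diazo-5-[5-methoxy-4-methyl-2-(triisopropylsilyloxy)phenyl]-6-methylhept-5-en-3-one | CC(=[N+]=[N-])C(=O)CC(=C(C)C)c1cc(OC)c(C)cc1O[Si](C(C)C)(C(C)C)C(C)C | intermediate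
17 | norcaradiene valence tautomer of 18 (cyclopropane C3a–C8–C8a) | O=C1CC(=C(C)C)[C@]23C(O[Si](C(C)C)(C(C)C)C(C)C)=CC(C)=C(OC)[C@H]2[C@]13C | intermediate (not isolated)
18 | (8aS)-7-methoxy-6,8a-dimethyl-3-(propan-2-ylidene)-4-(triisopropylsilyloxy)-2,3-dihydroazulen-1(8aH)-one | O=C1CC(=C(C)C)C2=C(O[Si](C(C)C)(C(C)C)C(C)C)C=C(C)C(OC)=C[C@]12C | intermediate
19 | (1R,8aS)-1β-alcohol of 18 | O[C@@H]1CC(=C(C)C)C2=C(O[Si](C(C)C)(C(C)C)C(C)C)C=C(C)C(OC)=C[C@]12C | intermediate
20 | (1R,8aS)-1β-acetate of 19 | CC(=O)O[C@@H]1CC(=C(C)C)C2=C(O[Si](C(C)C)(C(C)C)C(C)C)C=C(C)C(OC)=C[C@]12C | intermediate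
21 | tetrabutylammonium C4 dienolate from 20 | CCCC[N+](CCCC)(CCCC)CCCC.CC(=O)O[C@@H]1CC(=C(C)C)C2=C([O-])C=C(C)C(OC)=C[C@]12C | intermediate (not isolated)
22 | (1R,3aR,8aS)-7-methoxy-6,8a-dimethyl-4-oxo-3-(propan-2-ylidene)-1,2,3,3a,4,8a-hexahydroazulen-1-yl acetate | CC(=O)O[C@@H]1CC(=C(C)C)[C@H]2C(=O)C=C(C)C(OC)=C[C@]12C | intermediate
23 | 4α-alcohol of 22 (C7 enol ether intact) | CC(=O)O[C@@H]1CC(=C(C)C)[C@H]2[C@@H](O)C=C(C)C(OC)=C[C@]12C | intermediate (not isolated)
24 | (1R,3aR,4S,8aS)-4-hydroxy-6,8a-dimethyl-7-oxo-3-(propan-2-ylidene)-1,2,3,3a,4,7,8,8a-octahydroazulen-1-yl acetate | CC(=O)O[C@@H]1CC(=C(C)C)[C@H]2[C@@H](O)C=C(C)C(=O)C[C@]12C | intermediate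
25 | 4-hydroxybenzoic acid | OC(=O)c1ccc(O)cc1 | starting material
26 | tert-butyldimethylsilyl 4-(tert-butyldimethylsilyloxy)benzoate | CC(C)(C)[Si](C)(C)OC(=O)c1ccc(O[Si](C)(C)C(C)(C)C)cc1 | intermediate (not isolated)
27 | 4-(tert-butyldimethylsilyloxy)benzoic acid | OC(=O)c1ccc(O[Si](C)(C)C(C)(C)C)cc1 | intermediate
28 | (1R,3aR,4R,8aS)-1-acetoxy-6,8a-dimethyl-7-oxo-3-(propan-2-ylidene)-1,2,3,3a,4,7,8,8a-octahydroazulen-4-yl 4-(tert-butyldimethylsilyloxy)benzoate | CC(=O)O[C@@H]1CC(=C(C)C)[C@H]2[C@H](OC(=O)c3ccc(O[Si](C)(C)C(C)(C)C)cc3)C=C(C)C(=O)C[C@]12C | intermediate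
29 | β-epoxide of 28 (spiro oxirane at C3, oxygen β) | CC(=O)O[C@@H]1C[C@@](O3)(C3(C)C)[C@H]2[C@H](OC(=O)c4ccc(O[Si](C)(C)C(C)(C)C)cc4)C=C(C)C(=O)C[C@]12C | intermediate
30 | 3β-trimethylsilyloxy-3-isopropenyl compound (aryl silyl ether intact) | CC(=O)O[C@@H]1C[C@@](O[Si](C)(C)C)(C(C)=C)[C@H]2[C@H](OC(=O)c3ccc(O[Si](C)(C)C(C)(C)C)cc3)C=C(C)C(=O)C[C@]12C | intermediate (not isolated)
31 | (1R,3S,3aR,4R,8aS)-1-acetoxy-3-hydroxy-6,8a-dimethyl-7-oxo-3-(prop-1-en-2-yl)-1,2,3,3a,4,7,8,8a-octahydroazulen-4-yl 4-hydroxybenzoate | CC(=O)O[C@@H]1C[C@@](O)(C(C)=C)[C@H]2[C@H](OC(=O)c3ccc(O)cc3)C=C(C)C(=O)C[C@]12C | intermediate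
32 | (1R,3R,3aR,4R,8aS)-1-acetoxy-3-hydroxy-6,8a-dimethyl-7-oxo-3-(propan-2-yl)-1,2,3,3a,4,7,8,8a-octahydroazulen-4-yl 4-hydroxybenzoate | CC(=O)O[C@@H]1C[C@@](O)(C(C)C)[C@H]2[C@H](OC(=O)c3ccc(O)cc3)C=C(C)C(=O)C[C@]12C | target

Total step count: 19. Longest linear sequence: 16 steps (steps 1–3, 5–7, 9–14 and 16–19).

Steps most likely to fail

Step 10. Capture of the carbenoid by the neighbouring tetrasubstituted C3=CMe2 bond (closure to a bicyclo[2.1.0]pentanone and vinylogous Wolff fragmentation) may outrun addition to the arene. Fallback: the carbene step is run before the double bond is moved out of conjugation.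
- Setting out from 8, Me3SnOH gives, through trimethylstannyl (Z)-3-aryl-4-methylpent-2-enoate F1, the (Z)-3-aryl-4-methylpent-2-enoic acid F2.
- The chloroenamine converts F2 into (Z)-acid chloride F3, and diazoethane 14 gives (Z)-2-diazo-5-aryl-6-methylhept-4-en-3-one F4.
- In F4 the alkene is electron-poor and lies on the far side of the carbonyl group, out of reach of the carbene carbon, while the (Z) geometry holds the arene next to it.
- The same copper catalyst, with the appropriate ligand enantiomer, should lead through norcaradiene F5 to the cross-conjugated (8aS)-3-isopropylazulen-1(8aH)-one F6.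
- LiN(iPr)2/DMPU then removes the isopropyl methine proton, and kinetic protonation of lithium trienolate F7 at C2 with AcOH moves the double bond to the exocyclic position. This comes back to the route at 18.

Step 16. Loss of the activated axial C4 oxygen together with the antiperiplanar, allylic C3a hydrogen (elimination towards a cross-conjugated trienone) may outrun substitution at this hindered carbon. Fallback: the C4 configuration is set by the reductant and the ester is made with retention.
- Setting out from 22, (S)-Me-CBS oxazaborolidine with catecholborane (large flank C3a, small flank C5–H) should deliver hydride to the α face and give the 4β-alcohol with intact C7 enol ether F8.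
- 1 M HCl releases the 4β-hydroxy enone F9.
- Steglich esterification (EDC·HCl, DMAP) with 27 comes back to the route at 28.

Step 18. After ionisation of the epoxide, a semipinacol shift of a ring bond (enlargement of the five-membered ring to a cyclohexanone) may compete with loss of a methyl proton. Fallback: the allylic alcohol is made without an epoxide.
- Setting out from 28, the Schenck ene reaction (O2, tetraphenylporphyrin, visible light, CH2Cl2, 0 °C) on the open β face should give the tertiary 3β-allylic hydroperoxide F10.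
- PPh3 reduces F10 to the 3β-allylic alcohol with intact aryl silyl ether F11.
- HF·pyridine removes the silyl group and comes back to the route at 31.

Further compounds
F1 | step 10 | trimethylstannyl (Z)-3-[5-methoxy-4-methyl-2-(triisopropylsilyloxy)phenyl]-4-methylpent-2-enoate | C[Sn](C)(C)OC(=O)/C=C(\c1cc(OC)c(C)cc1O[Si](C(C)C)(C(C)C)C(C)C)C(C)C
F2 | step 10 | (Z)-3-[5-methoxy-4-methyl-2-(triisopropylsilyloxy)phenyl]-4-methylpent-2-enoic acid | OC(=O)/C=C(\c1cc(OC)c(C)cc1O[Si](C(C)C)(C(C)C)C(C)C)C(C)C
F3 | step 10 | (Z)-acid chloride of F2 | ClC(=O)/C=C(\c1cc(OC)c(C)cc1O[Si](C(C)C)(C(C)C)C(C)C)C(C)C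
F4 | step 10 | (Z)-2-diazo-5-[5-methoxy-4-methyl-2-(triisopropylsilyloxy)phenyl]-6-methylhept-4-en-3-one | CC(=[N+]=[N-])C(=O)/C=C(\c1cc(OC)c(C)cc1O[Si](C(C)C)(C(C)C)C(C)C)C(C)C
F5 | step 10 | norcaradiene valence tautomer of F6 | O=C1C=C(C(C)C)[C@]23C(O[Si](C(C)C)(C(C)C)C(C)C)=CC(C)=C(OC)[C@H]2[C@]13C
F6 | step 10 | (8aS)-3-isopropyl-7-methoxy-6,8a-dimethyl-4-(triisopropylsilyloxy)azulen-1(8aH)-one | O=C1C=C(C(C)C)C2=C(O[Si](C(C)C)(C(C)C)C(C)C)C=C(C)C(OC)=C[C@]12C
F7 | step 10 | lithium trienolate of F6 | [Li+].[O-]C1=CC(=C(C)C)C2=C(O[Si](C(C)C)(C(C)C)C(C)C)C=C(C)C(OC)=C[C@]12C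
F8 | step 16 | 4β-alcohol of 22 (C7 enol ether intact) | CC(=O)O[C@@H]1CC(=C(C)C)[C@H]2[C@H](O)C=C(C)C(OC)=C[C@]12C
F9 | step 16 | (1R,3aR,4R,8aS)-4-hydroxy-6,8a-dimethyl-7-oxo-3-(propan-2-ylidene)-1,2,3,3a,4,7,8,8a-octahydroazulen-1-yl acetate | CC(=O)O[C@@H]1CC(=C(C)C)[C@H]2[C@H](O)C=C(C)C(=O)C[C@]12C
F10 | step 18 | 3β-hydroperoxy-3-isopropenyl compound (aryl silyl ether intact) | CC(=O)O[C@@H]1C[C@@](OO)(C(C)=C)[C@H]2[C@H](OC(=O)c3ccc(O[Si](C)(C)C(C)(C)C)cc3)C=C(C)C(=O)C[C@]12C
F11 | step 18 | 3β-hydroxy-3-isopropenyl compound (aryl silyl ether intact) | CC(=O)O[C@@H]1C[C@@](O)(C(C)=C)[C@H]2[C@H](OC(=O)c3ccc(O[Si](C)(C)C(C)(C)C)cc3)C=C(C)C(=O)C[C@]12C
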